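**Plan**

1. Retrosynthesis: the C-5 methylene comes from a lactam carbonyl. The N-4–C-9a and N-4–C-5 bonds are then cut together in a retro-Schmidt sense, which re-forms a C-5–C-9a bond that the target does not have. This gives a cis-hydrindan-5-one with an azide at C-3. Further cuts are C-3–C-18 (vinylogous Mannich), the C-13 methyl and hydroxyl, the C-11–O/C-12–C-13 lactone, and the C-9=C-10 aldol bond back to cyclohexane-1,3-dione.
2. Enabling feature: C-9a is the aza-quaternary atom shared by the pyrrolidine, the azepane and the cyclopentane. As the all-carbon α-quaternary carbon of a cyclohexanone (C-5 to C-9a) it is easy to build, and its 1,2-shift from C-5 to nitrogen with retention turns it into the aza-quaternary centre.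
3. Forward ring order: cyclohexanedione → cyclopentenone (aldol) → fused γ-lactone → pendant γ-lactone → pyrrolidine and azepane together in the Schmidt step (azepane last) → removal of the lactam carbonyl.
4. Stereochemistry: C-9a from an enantiotopic-carbonyl-selective aldol condensation; C-12 by alkylation anti to the C-5 ketal; C-11 by Luche reduction anti to the C-12 chain; C-9 and C-10 by hydroxyl-directed hydrogenation; C-13 by convex-face hydroxylation then methylation; C-3 from the sulfinyl auxiliary, C-18 from the Mannich transition state, C-20 by hydrogenation anti to the C-18 substituent.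

Key step: step 20

Remark: locants in names follow the Stemona numbering of the target (C-1 to C-3 and N-4 pyrrolidine; N-4, C-5 to C-9, C-9a azepane; C-9, C-9a, C-12, C-11, C-10 cyclopentane; C-13, C-14 fused lactone; C-18 to C-21 pendant lactone).
Assumption: the sense of induction in step 16 is taken as written; if the opposite sense is found, the enantiomeric sulfinamide is used. In step 5 the catalyst enantiomer is chosen to deliver 8.

**Step 1**
Reactants: 1 cyclohexane-1,3-dione; 2 1-bromopent-2-yne
Product: 3 2-(pent-2-yn-1-yl)cyclohexane-1,3-dione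
Conditions: KOH, H2O, 0 °C to 50 °C
Reagents that add atoms: none
Why: C-alkylation of the dione enolate by a propargylic bromide in water should give the 2-substituted dione; no stereocentre is formed.

**Step 2**
Reactants: 3 2-(pent-2-yn-1-yl)cyclohexane-1,3-dione; 4 acrolein
Product: 5 3-[2,6-dioxo-1-(pent-2-yn-1-yl)cyclohexyl]propanal
Conditions: H2O, rt
Reagents that add atoms: none
Why: Michael addition of a 2-substituted 1,3-dione to acrolein should form the still prochiral quaternary carbon (future C-9a) and bring in C-1 to C-3 at the aldehyde level.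

**Step 3**
Reactants: 5 3-[2,6-dioxo-1-(pent-2-yn-1-yl)cyclohexyl]propanal
Product: 6 2-[2-(1,3-dioxolan-2-yl)ethyl]-2-(pent-2-yn-1-yl)cyclohexane-1,3-dione
Conditions: ethylene glycol (1.1 equiv), PPTS (cat.), benzene, reflux, Dean–Stark
Reagents that add atoms: ethylene glycol (OCCO)
Why: acetalization should take the aldehyde in preference to the two ring ketones, which flank a quaternary carbon.

**Step 4**
Reactants: 6 2-[2-(1,3-dioxolan-2-yl)ethyl]-2-(pent-2-yn-1-yl)cyclohexane-1,3-dione
Product: 7 2-[2-(1,3-dioxolan-2-yl)ethyl]-2-(2-oxopentyl)cyclohexane-1,3-dione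
Conditions: Ph3PAuNTf2 (2 mol %), H2O (3 equiv), 1,4-dioxane, 60 °C
Reagents that add atoms: water (O)
Why: gold-catalysed alkyne hydration in which 5-exo-dig participation of a ring carbonyl oxygen should place the new ketone on the alkyne carbon nearer the ring (future C-11).

**Step 5**
Reactants: 7 2-[2-(1,3-dioxolan-2-yl)ethyl]-2-(2-oxopentyl)cyclohexane-1,3-dione
Product: 8 (9aS)-bicyclic enedione, (7aS)-7a-[2-(1,3-dioxolan-2-yl)ethyl]-3-ethyl-4,5,6,7a-tetrahydro-1H-indene-2,7-dione (C-11 enone carbonyl, C-9=C-10 double bond, C-5 ketone)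
Conditions: 3,3′-bis(2,4,6-triisopropylphenyl)-1,1′-binaphthyl-2,2′-diyl hydrogen phosphate (5 mol %) of the enantiomeric series that gives the (9aS)-enedione, 4 Å molecular sieves, toluene, 80 °C
Reagents that add atoms: none
Why: Proposed new method: the chiral phosphoric acid should enolize the side-chain ketone toward C-10 and, while hydrogen-bonded to one of the two enantiotopic ring carbonyls, guide aldol addition and dehydration so that only that carbonyl becomes C-9 and C-9a is set as (S); the closest known reaction type is the acid- or amino-acid-catalysed desymmetrizing aldol condensation of 2,2-disubstituted cyclohexane-1,3-diones to six-membered enones (Hajos–Parrish type), here transferred to the 5-(enolendo) closure of a 1,4-diketone, which is known only in racemic form under acid or base.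

**Step 6**
Reactants: 8 (9aS)-bicyclic enedione
Product: 9 (9aS)-C-5 ethylene ketal of 8 (spiro-1,3-dioxolane at C-5; cyclopentenone unchanged)
Conditions: ethylene glycol, TsOH·H2O (cat.), benzene, reflux, Dean–Stark
Reagents that add atoms: ethylene glycol (OCCO)
Why: chemoselective ketalization of the saturated ketone over the conjugated enone carbonyl, as is usual for bicyclic enediones; no stereocentre changes.

**Step 7**
Reactants: 9 (9aS)-C-5 ethylene ketal; 10 tert-butyl bromoacetate
Product: 12 (9aS,12S)-enone ester with CH2CO2tBu at C-12 cis to the C-1 chain, via lithium dienolate 11 (not isolated)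
Conditions: LiN(iPr)2, THF, −78 °C; then 10, DMPU, −78 °C to −20 °C
Reagents that add atoms: none
Why: kinetic α′-deprotonation of the cyclopentenone and enolate alkylation; the electrophile should approach C-12 anti to the spiro-ketal carbon C-5, the bulkier of the two groups that C-9a holds above and below the enone plane, so that the side chain ends cis to the C-1 chain.

**Step 8**
Reactants: 12 (9aS,12S)-enone ester
Product: 13 (9aS,11S,12S)-allylic alcohol (11-OH cis to the C-12 side chain)
Conditions: NaBH4, CeCl3·7H2O, MeOH, −78 °C to 0 °C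
Reagents that add atoms: none
Why: Luche 1,2-reduction with hydride delivered anti to the adjacent C-12 side chain should give the cis alcohol while the tert-butyl ester resists lactonization.

**Step 9**
Reactants: 13 (9aS,11S,12S)-allylic alcohol
Product: 14 (9R,9aR,10S,11R,12S)-hydroxy ester (cis-hydrindane; H-9, H-10, 11-OH, the C-12 chain and the C-1 chain on one face; ethyl cis to C-8)
Conditions: [Ir(cod)(PCy3)(py)]PF6 (5 mol %), H2 (1 atm), CH2Cl2, rt
Reagents that add atoms: none
Why: hydroxyl-directed hydrogenation: iridium bound to the C-11 hydroxyl should deliver both hydrogens to the tetrasubstituted C-9=C-10 bond from the hydroxyl face, which sets C-9 and C-10 by syn addition.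

**Step 10**
Reactants: 14 (9R,9aR,10S,11R,12S)-hydroxy ester
Product: 15 (9R,9aR,10S,11R,12S)-tricyclic γ-lactone bis-dioxolane (lactone cis-fused at C-11/C-12, on the face opposite the six-membered ring)
Conditions: KOtBu (0.1 equiv), THF, 0 °C to rt
Reagents that add atoms: none
Why: alkoxide-catalysed intramolecular transesterification (5-exo-trig lactonization) of the cis γ-hydroxy ester; no stereocentre changes.

**Step 11**
Reactants: 15 tricyclic γ-lactone bis-dioxolane
Product: 18 (13R)-13-(triethylsilyloxy) lactone, via potassium lactone enolate 16 (not isolated), via potassium 13-alkoxide 17 (not isolated)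
Conditions: KN(SiMe3)2, THF, −78 °C; 2-(phenylsulfonyl)-3-phenyloxaziridine; then Et3SiCl, −78 °C to 0 °C
Reagents that add atoms: 2-(phenylsulfonyl)-3-phenyloxaziridine (O=S(=O)(c1ccccc1)N1OC1c1ccccc1); chlorotriethylsilane (CC[Si](Cl)(CC)CC)
Why: enolate hydroxylation with an N-sulfonyloxaziridine from the convex face of the cis-fused bicyclic lactone, followed by silylation of the alkoxide; the C-13 configuration is provisional because C-13 is enolized again in step 12.

**Step 12**
Reactants: 18 (13R)-13-(triethylsilyloxy) lactone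
Product: 20 (13S)-13-methyl-13-(triethylsilyloxy) lactone, via lithium silyloxy enolate 19 (not isolated)
Conditions: LiN(iPr)2, THF, DMPU, −78 °C; then MeI, −78 °C to −40 °C
Reagents that add atoms: iodomethane (CI)
Why: alkylation of the α-silyloxy lactone enolate; methyl iodide should enter from the convex face (the concave face is closed by C-9a and its C-1 chain), which puts methyl cis to H-12 and the oxygen on the concave face as in the target.

**Step 13**
Reactants: 20 (13S)-13-methyl-13-(triethylsilyloxy) lactone
Product: 21 C-3 aldehyde (C-5 ketal and silyl ether kept)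
Conditions: Et3SiOTf (2 equiv), 2,6-lutidine (3 equiv), CH2Cl2, 0 °C; then H2O
Reagents that add atoms: water (O)
Why: the silyl triflate–pyridine base method cleaves aldehyde-derived acetals through a pyridinium intermediate and is known to spare ketone-derived ketals, so only the C-3 dioxolane should open.

**Step 14**
Reactants: 21 C-3 aldehyde; 22 (R)-2-methylpropane-2-sulfinamide
Product: 23 (RS,E)-N-tert-butanesulfinyl aldimine
Conditions: Ti(OEt)4 (2 equiv), THF, rt
Reagents that add atoms: none
Why: titanium-alkoxide-mediated condensation of an aldehyde with tert-butanesulfinamide should give the (E)-sulfinimine; the protected C-5 ketone cannot compete.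

**Step 15**
Reactants: 24 3-methylfuran-2(5H)-one
Product: 25 3-methyl-2-(triisopropylsilyloxy)furan
Conditions: iPr3SiOTf, Et3N, CH2Cl2, 0 °C
Reagents that add atoms: triisopropylsilyl trifluoromethanesulfonate (CC(C)[Si](OS(=O)(=O)C(F)(F)F)(C(C)C)C(C)C)
Why: O-silylation of the butenolide dienolate is the standard route to 2-silyloxyfurans; no stereocentre is formed.

**Step 16**
Reactants: 23 (RS,E)-N-tert-butanesulfinyl aldimine; 25 3-methyl-2-(triisopropylsilyloxy)furan
Product: 26 (3S,18S)-N-sulfinyl aminoalkyl butenolide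
Conditions: Me3SiOTf (0.2 equiv), CH2Cl2, −78 °C; aqueous NaHCO3 work-up
Reagents that add atoms: none
Why: vinylogous Mukaiyama–Mannich addition of the furan C-5 to the activated sulfinimine; the (R)-sulfinyl group should fix C-3 as (S) through an open transition state with attack anti to tert-butyl, and the antiperiplanar approach usual for silyloxyfurans should give the threo (18S) butenolide.

**Step 17**
Reactants: 26 (3S,18S)-N-sulfinyl aminoalkyl butenolide
Product: 27 (3S,18S,20S)-N-sulfinyl aminoalkyl γ-lactone
Conditions: H2 (1 atm), Pd/C (10% palladium on carbon), EtOAc, rt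
Reagents that add atoms: none
Why: heterogeneous hydrogenation of the butenolide from the face opposite the C-18 substituent should give the cis-2,4-disubstituted lactone, which sets C-20.

**Step 18**
Reactants: 27 (3S,18S,20S)-N-sulfinyl aminoalkyl γ-lactone
Product: 29 (3S)-azide (C-5 ketal and silyl ether kept), via ammonium chloride 28 (not isolated)
Conditions: HCl (4 M in 1,4-dioxane), MeOH (5 equiv), CH2Cl2, 0 °C; then imidazole-1-sulfonyl azide hydrochloride, K2CO3, CuSO4·5H2O (cat.), MeOH, 0 °C to rt
Reagents that add atoms: imidazole-1-sulfonyl azide hydrochloride ([N-]=[N+]=NS(=O)(=O)n1ccnc1.Cl)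
Why: acid cleavage of the N–S bond followed by copper-catalysed diazo transfer converts the amine into the azide with retention at C-3; the ketone is still masked, so the free amine cannot condense with it.

**Step 19**
Reactants: 29 (3S)-azide
Product: 30 azido hydroxy ketone (C-5 ketone, free 13-OH)
Conditions: 2 M HCl, THF, 40 °C
Reagents that add atoms: water (O)
Why: aqueous acid hydrolysis of the hindered ketal and of the tertiary silyl ether; azide and lactones should be stable and no stereocentre is touched.

**Step 20**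
Reactants: 30 azido hydroxy ketone
Product: 32 lactam (5-oxo derivative of the target), via aminodiazonium triflate 31 (not isolated)
Conditions: TfOH (3 equiv), CH2Cl2, 0 °C to rt
Reagents that add atoms: none
Why: Protonation of the C-5 ketone lets the internal azide nitrogen add to the carbonyl (6-exo-trig) to give the azidohydrin 31, a six-membered ring N-4/C-3/C-2/C-1/C-9a/C-5 in which the N2+ group can lie equatorial and antiperiplanar to the C-5–C-9a bond; C-9a then migrates from C-5 to nitrogen as N2 leaves and the hemiaminal collapses to the lactam carbonyl. This is the intramolecular Schmidt reaction of an alkyl azide with a ketone, known for 2-(3-azidopropyl)cycloalkanones including cases with a quaternary migrating carbon. The azepane is closed by ring expansion of the cyclohexanone (nitrogen inserted between C-5 and C-9a) and the pyrrolidine by ring contraction of the six-membered azidohydrin in the same 1,2-shift, so the azepane is the last ring of the skeleton to form. No new stereocentre is created: the shift is suprafacial with retention at C-9a, so nitrogen takes the place that C-5 held and the all-carbon quaternary centre becomes the (9aR) aza-quaternary centre, while C-3 keeps its C–N bond. The step needs migration of C-9a and not of C-6 (which would give a bridged lactam); the antiperiplanar alignment in the chair azidohydrin and the higher migratory aptitude of the fully substituted carbon should secure this, and the two lactones and the tertiary alcohol are inert to the acid.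

**Step 21**
Reactants: 32 lactam
Product: 33 CNP0260919.4 (target)
Conditions: RhH(CO)(PPh3)3 (1 mol %), Ph2SiH2 (3 equiv), THF, rt; then 1 M HCl work-up
Reagents that add atoms: none
Why: rhodium-hydride-catalysed hydrosilylation reduces tertiary amides to amines in the presence of esters, so the lactam carbonyl should be removed while both γ-lactones survive; any silyl ether formed at the tertiary alcohol is cleaved on work-up.

**Compound list**

1 | cyclohexane-1,3-dione | O=C1CCCC(=O)C1 | starting material
2 | 1-bromopent-2-yne | CCC#CCBr | starting material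
3 | 2-(pent-2-yn-1-yl)cyclohexane-1,3-dione | CCC#CCC1C(=O)CCCC1=O | intermediate
4 | acrolein | C=CC=O | starting material
5 | 3-[2,6-dioxo-1-(pent-2-yn-1-yl)cyclohexyl]propanal | CCC#CCC1(CCC=O)C(=O)CCCC1=O | intermediate
6 | 2-[2-(1,3-dioxolan-2-yl)ethyl]-2-(pent-2-yn-1-yl)cyclohexane-1,3-dione | CCC#CCC1(CCC2OCCO2)C(=O)CCCC1=O | intermediate
7 | 2-[2-(1,3-dioxolan-2-yl)ethyl]-2-(2-oxopentyl)cyclohexane-1,3-dione | CCCC(=O)CC1(CCC2OCCO2)C(=O)CCCC1=O | intermediate
8 | (9aS)-bicyclic enedione, (7aS)-7a-[2-(1,3-dioxolan-2-yl)ethyl]-3-ethyl-4,5,6,7a-tetrahydro-1H-indene-2,7-dione | CCC1=C2CCCC(=O)[C@@]2(CCC3OCCO3)CC1=O | intermediate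
9 | (9aS)-C-5 ethylene ketal of 8 | CCC1=C2CCCC3(OCCO3)[C@@]2(CCC4OCCO4)CC1=O | intermediate
10 | tert-butyl bromoacetate | CC(C)(C)OC(=O)CBr | starting material
11 | lithium dienolate of 9 (C-11/C-12) | CCC1=C2CCCC3(OCCO3)[C@@]2(CCC4OCCO4)C=C1[O-].[Li+] | intermediate
12 | (9aS,12S)-enone ester, CH2CO2tBu at C-12 cis to the C-1 chain | CCC1=C2CCCC3(OCCO3)[C@@]2(CCC4OCCO4)[C@H](CC(=O)OC(C)(C)C)C1=O | intermediate
13 | (9aS,11S,12S)-allylic alcohol | CCC1=C2CCCC3(OCCO3)[C@@]2(CCC4OCCO4)[C@H](CC(=O)OC(C)(C)C)[C@@H]1O | intermediate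
14 | (9R,9aR,10S,11R,12S)-hydroxy ester, cis-hydrindane | CC[C@@H]1[C@@H](O)[C@@H](CC(=O)OC(C)(C)C)[C@]2(CCC3OCCO3)C3(OCCO3)CCC[C@H]12 | intermediate
15 | (9R,9aR,10S,11R,12S)-tricyclic γ-lactone bis-dioxolane | CC[C@@H]1[C@H]2OC(=O)C[C@H]2[C@]2(CCC3OCCO3)C3(OCCO3)CCC[C@H]12 | intermediate
16 | potassium lactone enolate of 15 | CC[C@@H]1[C@H]2OC([O-])=C[C@H]2[C@]2(CCC3OCCO3)C3(OCCO3)CCC[C@H]12.[K+] | intermediate
17 | potassium (13R)-13-alkoxide of the lactone | CC[C@@H]1[C@H]2OC(=O)[C@H]([O-])[C@H]2[C@]2(CCC3OCCO3)C3(OCCO3)CCC[C@H]12.[K+] | intermediate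
18 | (13R)-13-(triethylsilyloxy) lactone | CC[C@@H]1[C@H]2OC(=O)[C@H](O[Si](CC)(CC)CC)[C@H]2[C@]2(CCC3OCCO3)C3(OCCO3)CCC[C@H]12 | intermediate
19 | lithium enolate of 18 | CC[C@@H]1[C@H]2OC([O-])=C(O[Si](CC)(CC)CC)[C@H]2[C@]2(CCC3OCCO3)C3(OCCO3)CCC[C@H]12.[Li+] | intermediate
20 | (13S)-13-methyl-13-(triethylsilyloxy) lactone | CC[C@@H]1[C@H]2OC(=O)[C@@](C)(O[Si](CC)(CC)CC)[C@H]2[C@]2(CCC3OCCO3)C3(OCCO3)CCC[C@H]12 | intermediate
21 | C-3 aldehyde (C-5 ketal, 13-OSiEt3) | CC[C@@H]1[C@H]2OC(=O)[C@@](C)(O[Si](CC)(CC)CC)[C@H]2[C@]2(CCC=O)C3(OCCO3)CCC[C@H]12 | intermediate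
22 | (R)-2-methylpropane-2-sulfinamide | CC(C)(C)[S@@](=O)N | starting material
23 | (RS,E)-N-tert-butanesulfinyl aldimine | CC[C@@H]1[C@H]2OC(=O)[C@@](C)(O[Si](CC)(CC)CC)[C@H]2[C@]2(CC/C=N/[S@](=O)C(C)(C)C)C3(OCCO3)CCC[C@H]12 | intermediate
24 | 3-methylfuran-2(5H)-one | CC1=CCOC1=O | starting material
25 | 3-methyl-2-(triisopropylsilyloxy)furan | CC1=C(O[Si](C(C)C)(C(C)C)C(C)C)OC=C1 | intermediate
26 | (3S,18S)-N-sulfinyl aminoalkyl butenolide | CC[C@@H]1[C@H]2OC(=O)[C@@](C)(O[Si](CC)(CC)CC)[C@H]2[C@]2(CC[C@@H]([C@@H]4C=C(C)C(=O)O4)N[S@](=O)C(C)(C)C)C3(OCCO3)CCC[C@H]12 | intermediate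
27 | (3S,18S,20S)-N-sulfinyl aminoalkyl γ-lactone | CC[C@@H]1[C@H]2OC(=O)[C@@](C)(O[Si](CC)(CC)CC)[C@H]2[C@]2(CC[C@@H]([C@@H]4C[C@H](C)C(=O)O4)N[S@](=O)C(C)(C)C)C3(OCCO3)CCC[C@H]12 | intermediate
28 | (3S)-ammonium chloride | CC[C@@H]1[C@H]2OC(=O)[C@@](C)(O[Si](CC)(CC)CC)[C@H]2[C@]2(CC[C@@H]([C@@H]4C[C@H](C)C(=O)O4)[NH3+])C3(OCCO3)CCC[C@H]12.[Cl-] | intermediate
29 | (3S)-azide (C-5 ketal, 13-OSiEt3) | CC[C@@H]1[C@H]2OC(=O)[C@@](C)(O[Si](CC)(CC)CC)[C@H]2[C@]2(CC[C@@H]([C@@H]4C[C@H](C)C(=O)O4)N=[N+]=[N-])C3(OCCO3)CCC[C@H]12 | intermediate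
30 | azido hydroxy ketone (3S,9R,9aR,10S,11R,12S,13S,18S,20S) | CC[C@@H]1[C@H]2OC(=O)[C@@](C)(O)[C@H]2[C@]2(CC[C@@H]([C@@H]3C[C@H](C)C(=O)O3)N=[N+]=[N-])C(=O)CCC[C@H]12 | intermediate
31 | aminodiazonium triflate (azidohydrin, C-5 epimers) | CC[C@@H]1[C@H]2OC(=O)[C@@](C)(O)[C@H]2[C@]23CC[C@@H]([C@@H]4C[C@H](C)C(=O)O4)N([N+]#N)C2(O)CCC[C@H]13.[O-]S(=O)(=O)C(F)(F)F | intermediate
32 | lactam, 5-oxo derivative of the target | CC[C@@H]1[C@H]2OC(=O)[C@@](C)(O)[C@H]2[C@]23CC[C@@H]([C@@H]4C[C@H](C)C(=O)O4)N2C(=O)CCC[C@H]13 | intermediate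
33 | CNP0260919.4, (3S,9R,9aR,10S,11R,12S,13S,18S,20S) | CC[C@@H]1[C@H]2OC(=O)[C@@](C)(O)[C@H]2[C@]23CC[C@@H]([C@@H]4C[C@H](C)C(=O)O4)N2CCCC[C@H]13 | target

**Step count**

Total steps: 21. Longest linear sequence: 20 (steps 1 to 14 and 16 to 21).

**Steps most likely to fail**

Step 5 (Proposed new method). The 5-(enolendo) closure may not turn over under the chiral acid, or the two ring carbonyls may be poorly discriminated, giving low enantiomeric purity. Fallback with known chemistry, setting out from 7: racemic aldol condensation with pyrrolidine and acetic acid gives the racemic enedione F1. Ketalization as in step 6 gives the racemic ketal F2. Corey–Bakshi–Shibata reduction with the (R)-methyl oxazaborolidine and BH3·SMe2 reduces the enone carbonyl of both enantiomers with the same facial sense, so the diastereomeric allylic alcohols (9aS,11S)-alcohol F3 and (9aR,11S)-alcohol F4 form and are separated by chromatography. Oxidation of F3 with MnO2 comes back to the route at 9.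

Step 7. The enolate alkylation may discriminate poorly between the two faces, or may occur from the ketal face; the wrong C-12 configuration would then be relayed to C-11, C-10 and C-9. Fallback, setting out from 8: NaBH4 reduces only the saturated C-5 ketone to the hydroxy enone F5. Aldol condensation at C-12 with tert-butyl glyoxylate (LiN(SiMe3)2, then mesylation and elimination with DBU) gives the exocyclic (E)-alkylidene F6. Hydrogenation with [Ir(cod)(PCy3)(py)]PF6 and one equivalent of H2, directed by the C-5 hydroxyl, delivers H-12 from the face of C-5 and gives the hydroxy enone ester F7 with the side chain cis to the C-1 chain. Dess–Martin oxidation gives the diketone F8, and ketalization of its C-5 ketone (Me3SiOCH2CH2OSiMe3, Me3SiOTf, −78 °C) comes back to the route at 12.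

Step 20. The secondary azide may add too slowly to the hindered ketone next to the quaternary carbon, C-6 may migrate instead of C-9a to give a bridged lactam, or the strong acid may cause elimination at the azide. Fallback, setting out from 30: Staudinger reduction with PMe3 and intramolecular aza-Wittig condensation give the cyclic imine F9 (N-4=C-5). Oxidation with mCPBA gives the oxaziridine F10. Irradiation at 254 nm in MeCN rearranges the oxaziridine to the lactam; the bond anti to the nitrogen lone pair migrates, and because C-3 and C-9a sit in one six-membered ring this bond is C-5–C-9a. The fallback comes back to the route at 32.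

**Further compounds**

F1 | step 5 | racemic enedione (rac-8) | CCC1=C2CCCC(=O)C2(CCC3OCCO3)CC1=O
F2 | step 5 | racemic C-5 ethylene ketal (rac-9) | CCC1=C2CCCC3(OCCO3)C2(CCC4OCCO4)CC1=O
F3 | step 5 | (9aS,11S)-allylic alcohol | CCC1=C2CCCC3(OCCO3)[C@@]2(CCC4OCCO4)C[C@@H]1O
F4 | step 5 | (9aR,11S)-allylic alcohol | CCC1=C2CCCC3(OCCO3)[C@]2(CCC4OCCO4)C[C@@H]1O
F5 | step 7 | C-5 hydroxy enone (OH cis to the C-1 chain) | CCC1=C2CCC[C@H](O)[C@@]2(CCC3OCCO3)CC1=O
F6 | step 7 | (E)-C-12 alkylidene hydroxy enone ester | CCC1=C2CCC[C@H](O)[C@@]2(CCC3OCCO3)/C(=C\C(=O)OC(C)(C)C)C1=O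
F7 | step 7 | (12S)-hydroxy enone ester | CCC1=C2CCC[C@H](O)[C@@]2(CCC3OCCO3)[C@H](CC(=O)OC(C)(C)C)C1=O
F8 | step 7 | (9aS,12S)-diketone ester | CCC1=C2CCCC(=O)[C@@]2(CCC3OCCO3)[C@H](CC(=O)OC(C)(C)C)C1=O
F9 | step 20 | cyclic imine (N-4=C-5) | CC[C@@H]1[C@H]2OC(=O)[C@@](C)(O)[C@H]2[C@]23CC[C@@H]([C@@H]4C[C@H](C)C(=O)O4)N=C2CCC[C@H]13
F10 | step 20 | oxaziridine (N-4, C-5, O) | CC[C@@H]1[C@H]2OC(=O)[C@@](C)(O)[C@H]2[C@]23CC[C@@H]([C@@H]4C[C@H](C)C(=O)O4)N4OC24CCC[C@H]13
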